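**Retrosynthetic overview**

1. The target is (2S)-5-hydroxy-7-methoxy-8-prenyl-4'-hydroxyflavanone. The plan rests on ring A: a phloroglucinol whose three oxygens (O1, O5, O7) and the prenylated carbon C8 must each be distinguished, which a ring A built de novo with a single free OH (O1, between C8 and the unsubstituted C4a) achieves.
2. C2–aryl bond: asymmetric 1,4-addition of an arylboronic acid to 5-hydroxy-7-methoxy-8-prenylchromone sets C2. The O5 ethyl group is removed by peri-chelation one step earlier, while the molecule is still achiral.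
3. Ring C (chromone): from the O1 phenol by base-mediated ortho-formylation at C4a, ethynyl addition, oxidation and 6-endo closure, avoiding acids that would cyclise the ortho-prenylphenol.
4. Ring A: benzannulation of 3-ethoxycyclobutenone with the prenylated methoxyalkyne, forming C8–C8a and C6–C7 ([2+2]) and C4a–C8a (6π closure).
5. Order of ring formation: ring A (step 3), ring C (step 7); ring B arrives intact with the boronic acid (step 9).

Key step: step 3

Assumption: the (S)-configured biaryl bisphosphine is taken to deliver the aryl group to chromone C2 with the same enone-face preference that (S)-BINAP shows for cyclohex-2-enone, which corresponds to (2S); the antipodal ligand is used if the sense proves opposite.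

**Route**

Step 1
Reactants: 1 ethoxyacetylene; 2 acetyl chloride
Product: 4 3-ethoxycyclobut-2-en-1-one, via ketene 3 (not isolated)
Conditions: Et3N, Et2O, 0 °C to rt, slow addition of 2
Reagents that add atoms: none
Why: Dehydrochlorination of acetyl chloride by Et3N generates ketene in the presence of the electron-rich ynol ether, and the ketene–alkyne [2+2] cycloaddition joins the ketene carbonyl carbon to the unsubstituted alkyne carbon to give the vinylogous ester.

Step 2
Reactants: 5 chloroacetaldehyde dimethyl acetal; 6 prenyl bromide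
Product: 8 1-methoxy-5-methylhex-4-en-1-yne, via lithium methoxyacetylide 7 (not isolated)
Conditions: LiNEt2 (3 equiv, from Et2NH and n-BuLi), THF, 0 °C; then 6 (1.3 equiv), DMPU, -78 °C to rt
Reagents that add atoms: none
Why: Double elimination (HCl, then MeOH) from the chloroacetal with three equivalents of amide base is a known one-pot entry to lithium alkoxyacetylides, and the acetylide is C-alkylated by the primary allylic bromide at its unhindered terminus (SN2).

Step 3
Reactants: 4 3-ethoxycyclobut-2-en-1-one (1.5 equiv); 8 1-methoxy-5-methylhex-4-en-1-yne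
Product: 13 5-ethoxy-3-methoxy-2-(3-methylbut-2-enyl)phenol, via vinylketene 9 (not isolated), via 4-vinylcyclobutenone 10 (not isolated), via dienylketene 11 (not isolated), via cyclohexadienone 12 (not isolated)
Conditions: toluene, 90 to 120 °C, sealed tube, Ar; then KOH, MeOH, rt (cleaves any aryl ester formed by ketene capture)
Reagents that add atoms: none
Why: Heating opens cyclobutenone 4 by 4π electrocyclic cleavage of its C1–C4 bond to vinylketene 9, whose ketene C=C adds across the ynol ether in a [2+2] to give 10; a second 4π opening gives dienylketene 11, which closes to 12 and tautomerises to 13. The closest known reaction type is the Danheiser benzannulation of cyclobutenones with alkoxy- and siloxyalkynes. Ring A is closed by a thermal 6π electrocyclisation that re-forms the C4a–C8a bond, after the [2+2] has made C8–C8a and C6–C7. No stereocentre is created, the one in 10 being lost on ring opening. The step needs a single regiochemical outcome in the [2+2], and the polarity of the ynol ether should provide it: the nucleophilic prenyl-bearing carbon bonds to the electrophilic ketene carbonyl carbon (future C8a) and the methoxy-bearing carbon to the ketene α-carbon (future C6). The phenol should therefore carry its only OH (O1) between the prenyl carbon C8 and the unsubstituted C4a, with OMe fixed at C7 and OEt at C5.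

Step 4
Reactants: 13 5-ethoxy-3-methoxy-2-(3-methylbut-2-enyl)phenol
Product: 14 6-ethoxy-2-hydroxy-4-methoxy-3-(3-methylbut-2-enyl)benzaldehyde
Conditions: (CH2O)n, MgCl2, Et3N, MeCN, reflux
Reagents that add atoms: paraformaldehyde (formaldehyde source), C=O
Why: Casnati–Skattebøl ortho-formylation, in which the magnesium phenoxide delivers formaldehyde through a chelate to the only free ortho carbon (future C4a) and a second formaldehyde oxidises the benzylic alkoxide, all under basic conditions that leave the para position and the acid-sensitive ortho-prenylphenol untouched.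

Step 5
Reactants: 14 6-ethoxy-2-hydroxy-4-methoxy-3-(3-methylbut-2-enyl)benzaldehyde
Product: 15 1-[6-ethoxy-2-hydroxy-4-methoxy-3-(3-methylbut-2-enyl)phenyl]prop-2-yn-1-ol (racemic)
Conditions: HC≡CMgBr (3 equiv), THF, 0 °C to rt; sat. aq. NH4Cl; crude product used directly
Reagents that add atoms: ethynylmagnesium bromide, C#C[Mg]Br
Why: Grignard 1,2-addition to the aldehyde after the first equivalent has deprotonated the phenol; the new carbinol centre is racemic and is destroyed in step 6.

Step 6
Reactants: 15 1-[6-ethoxy-2-hydroxy-4-methoxy-3-(3-methylbut-2-enyl)phenyl]prop-2-yn-1-ol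
Product: 16 1-[6-ethoxy-2-hydroxy-4-methoxy-3-(3-methylbut-2-enyl)phenyl]prop-2-yn-1-one
Conditions: activated MnO2 (excess), CH2Cl2, rt
Reagents that add atoms: none
Why: MnO2 oxidation of a doubly activated (benzylic and propargylic) alcohol to the ynone under neutral heterogeneous conditions that should spare the phenol and the prenyl alkene.

Step 7
Reactants: 16 1-[6-ethoxy-2-hydroxy-4-methoxy-3-(3-methylbut-2-enyl)phenyl]prop-2-yn-1-one
Product: 18 5-ethoxy-7-methoxy-8-(3-methylbut-2-enyl)-4H-chromen-4-one, via enaminone 17 (not isolated)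
Conditions: Et2NH, EtOH, rt; then AcOH, 60 °C
Reagents that add atoms: none
Why: Aza-Michael addition of the amine to the terminal ynone gives the β-aminoenone, whose amine is displaced by the single ortho-phenol (O1) in a 6-endo addition–elimination, the standard enaminone route to 2,3-unsubstituted chromones, which avoids the 5-exo closure open to direct base cyclisation.

Step 8
Reactants: 18 5-ethoxy-7-methoxy-8-(3-methylbut-2-enyl)-4H-chromen-4-one
Product: 19 5-hydroxy-7-methoxy-8-(3-methylbut-2-enyl)-4H-chromen-4-one
Conditions: anhydrous MgI2 (3 equiv), toluene, 80 °C; then 1 M HCl, 0 °C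
Reagents that add atoms: none
Why: Chelation-directed ether cleavage, in which MgI2 binds the C4 carbonyl and the peri oxygen O5 and iodide removes the ethyl group by SN2, while the non-chelated 7-OMe and the prenyl alkene (no adjacent free OH, no protic acid) should remain; it is done on the achiral chromone so that no stereocentre is exposed.

Step 9
Reactants: 19 5-hydroxy-7-methoxy-8-(3-methylbut-2-enyl)-4H-chromen-4-one; 20 4-(tert-butyldimethylsilyloxy)phenylboronic acid (2.5 equiv)
Product: 21 (2S)-2-[4-(tert-butyldimethylsilyloxy)phenyl]-5-hydroxy-7-methoxy-8-(3-methylbut-2-enyl)chroman-4-one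
Conditions: [Rh(OH)(cod)]2 (2.5 mol%), (S)-MeO-F12-BIPHEP [(S)-2,2'-bis[bis(3,4,5-trifluorophenyl)phosphino]-6,6'-dimethoxy-1,1'-biphenyl] (6 mol%), dioxane/H2O (10:1), 40 °C, no added base
Reagents that add atoms: none
Why: Hayashi–Miyaura asymmetric 1,4-addition, in which the arylrhodium species inserts the chromone C2=C3 bond on the face selected by the (S)-bisphosphine (catalyst control, C2 set as S) and the oxa-π-allyl is protonated by water; base-free mild conditions limit retro-oxa-Michael ring opening.

Step 10
Reactants: 21 (2S)-2-[4-(tert-butyldimethylsilyloxy)phenyl]-5-hydroxy-7-methoxy-8-(3-methylbut-2-enyl)chroman-4-one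
Product: 22 Mundulea flavanone B
Conditions: Et3N·3HF, THF, 0 °C to rt
Reagents that add atoms: none
Why: Fluoride cleavage of the aryl silyl ether with a buffered, weakly acidic fluoride source avoids the basic conditions under which C2 could epimerise through chalcone formation.

**Compound list**

1 | ethoxyacetylene (ethoxyethyne) | C#COCC | starting material
2 | acetyl chloride | CC(=O)Cl | starting material
3 | ketene (ethenone) | C=C=O | intermediate
4 | 3-ethoxycyclobut-2-en-1-one | CCOC1=CC(=O)C1 | intermediate
5 | chloroacetaldehyde dimethyl acetal (2-chloro-1,1-dimethoxyethane) | COC(CCl)OC | starting material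
6 | prenyl bromide (1-bromo-3-methylbut-2-ene) | CC(C)=CCBr | starting material
7 | lithium methoxyacetylide | [Li]C#COC | intermediate
8 | 1-methoxy-5-methylhex-4-en-1-yne | COC#CCC=C(C)C | intermediate
9 | 3-ethoxybuta-1,3-dien-1-one ((1-ethoxyvinyl)ketene) | CCOC(=C)C=C=O | intermediate
10 | 4-(1-ethoxyvinyl)-3-methoxy-2-(3-methylbut-2-enyl)cyclobut-2-en-1-one (racemic) | CCOC(=C)C1C(OC)=C(CC=C(C)C)C1=O | intermediate
11 | (3E)-5-ethoxy-3-methoxy-2-(3-methylbut-2-enyl)hexa-1,3,5-trien-1-one (ketene and ethoxyvinyl termini cis) | CCOC(=C)/C=C(OC)\C(CC=C(C)C)=C=O | intermediate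
12 | 5-ethoxy-3-methoxy-2-(3-methylbut-2-enyl)cyclohexa-2,4-dien-1-one | CCOC1=CC(OC)=C(CC=C(C)C)C(=O)C1 | intermediate
13 | 5-ethoxy-3-methoxy-2-(3-methylbut-2-enyl)phenol | CCOc1cc(O)c(CC=C(C)C)c(OC)c1 | intermediate
14 | 6-ethoxy-2-hydroxy-4-methoxy-3-(3-methylbut-2-enyl)benzaldehyde | CCOc1cc(OC)c(CC=C(C)C)c(O)c1C=O | intermediate
15 | 1-[6-ethoxy-2-hydroxy-4-methoxy-3-(3-methylbut-2-enyl)phenyl]prop-2-yn-1-ol (racemic) | CCOc1cc(OC)c(CC=C(C)C)c(O)c1C(O)C#C | intermediate
16 | 1-[6-ethoxy-2-hydroxy-4-methoxy-3-(3-methylbut-2-enyl)phenyl]prop-2-yn-1-one | CCOc1cc(OC)c(CC=C(C)C)c(O)c1C(=O)C#C | intermediate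
17 | (E)-3-(diethylamino)-1-[6-ethoxy-2-hydroxy-4-methoxy-3-(3-methylbut-2-enyl)phenyl]prop-2-en-1-one | CCOc1cc(OC)c(CC=C(C)C)c(O)c1C(=O)/C=C/N(CC)CC | intermediate
18 | 5-ethoxy-7-methoxy-8-(3-methylbut-2-enyl)-4H-chromen-4-one | CCOc1cc(OC)c(CC=C(C)C)c2occc(=O)c12 | intermediate
19 | 5-hydroxy-7-methoxy-8-(3-methylbut-2-enyl)-4H-chromen-4-one | COc1cc(O)c2c(=O)ccoc2c1CC=C(C)C | intermediate
20 | 4-(tert-butyldimethylsilyloxy)phenylboronic acid | CC(C)(C)[Si](C)(C)Oc1ccc(B(O)O)cc1 | starting material
21 | (2S)-2-[4-(tert-butyldimethylsilyloxy)phenyl]-5-hydroxy-7-methoxy-8-(3-methylbut-2-enyl)chroman-4-one | COc1cc(O)c2c(c1CC=C(C)C)O[C@H](c1ccc(O[Si](C)(C)C(C)(C)C)cc1)CC2=O | intermediate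
22 | Mundulea flavanone B, (2S)-5-hydroxy-2-(4-hydroxyphenyl)-7-methoxy-8-(3-methylbut-2-enyl)chroman-4-one | COc1cc(O)c2c(c1CC=C(C)C)O[C@H](c1ccc(O)cc1)CC2=O | target

**Step count**

Total steps: 10. Longest linear sequence: 9 steps (step 1 or step 2, then steps 3 to 10).

**Steps most likely to fail**

Step 3 (benzannulation). The donor-stabilised cyclobutenone may open only at temperatures where vinylketene 9 oligomerises, or is consumed by phenol already formed, faster than the hindered internal ynol ether captures it. The fallback sets out from alkyne 8 and generates the same vinylketene at room temperature by photochemical Wolff rearrangement, the diazo-ketone variant of this benzannulation. Ethyl vinyl ether is lithiated (t-BuLi, THF, -78 to 0 °C) to 1-ethoxyvinyllithium F1 and acylated with N-methoxy-N-methylacetamide to 3-ethoxybut-3-en-2-one F2. Claisen trifluoroacetylation (LiHMDS, CF3CO2CH2CF3, -78 °C) gives 5-ethoxy-1,1,1-trifluorohex-5-ene-2,4-dione F3, and detrifluoroacetylative diazo transfer (MsN3, Et3N, H2O, MeCN) gives 1-diazo-3-ethoxybut-3-en-2-one F4. Irradiation of F4 with 8 in CH2Cl2 at rt, then warming to 80 °C, should pass through 9 to 12 and return to the route at phenol 13.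

Step 9 (asymmetric 1,4-addition). Insertion into the electron-rich, hydrogen-bonded chromone may be slow and poorly face-selective, and the enantiomeric purity may erode by reversible ring opening over long reaction times. The fallback sets out from chromone 19 and moves stereocontrol from the C–C bond formation to a kinetic resolution. Ligand-free [Rh(OH)(cod)]2 with boronic acid 20 in dioxane/H2O should give the racemic silyl flavanone F5. Noyori asymmetric transfer hydrogenation (RuCl[(R,R)-TsDPEN](p-cymene), HCO2H/Et3N) is expected to reduce the (2R)-enantiomer to the cis-(2R,4R)-flavan-4-ol F6 and leave the (2S)-ketone, which is separated by chromatography and rejoins the route at 21.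

Step 1 (ketene [2+2]). Ketene made from acetyl chloride and Et3N may dimerise or be acylated faster than the ynol ether traps it, and the vinylogous ester product is prone to hydrolysis on isolation. The fallback sets out from ethoxyacetylene 1 and uses a ketene that is generated cleanly and is more electrophilic. Dichloroketene F7 (from trichloroacetyl chloride and Zn–Cu couple, Et2O/DME, rt) should add to 1 to give 4,4-dichloro-3-ethoxycyclobut-2-en-1-one F8. Reductive dechlorination (Zn, AcOH, TMEDA, EtOH, 0 °C) returns to the route at cyclobutenone 4.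

**Further compounds**

F1 | step 3 | 1-ethoxyvinyllithium | [Li]C(=C)OCC
F2 | step 3 | 3-ethoxybut-3-en-2-one | CCOC(=C)C(C)=O
F3 | step 3 | 5-ethoxy-1,1,1-trifluorohex-5-ene-2,4-dione | CCOC(=C)C(=O)CC(=O)C(F)(F)F
F4 | step 3 | 1-diazo-3-ethoxybut-3-en-2-one | CCOC(=C)C(=O)C=[N+]=[N-]
F5 | step 9 | racemic 2-[4-(tert-butyldimethylsilyloxy)phenyl]-5-hydroxy-7-methoxy-8-(3-methylbut-2-enyl)chroman-4-one | COc1cc(O)c2c(c1CC=C(C)C)OC(c1ccc(O[Si](C)(C)C(C)(C)C)cc1)CC2=O
F6 | step 9 | (2R,4R)-2-[4-(tert-butyldimethylsilyloxy)phenyl]-7-methoxy-8-(3-methylbut-2-enyl)chromane-4,5-diol | COc1cc(O)c2c(c1CC=C(C)C)O[C@@H](c1ccc(O[Si](C)(C)C(C)(C)C)cc1)C[C@H]2O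
F7 | step 1 | dichloroketene | ClC(Cl)=C=O
F8 | step 1 | 4,4-dichloro-3-ethoxycyclobut-2-en-1-one | CCOC1=CC(=O)C1(Cl)Cl
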